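# Proposed synthesis of CNP0210582.1 by a chelated dianion Ireland–Claisen rearrangement

Atom labels used throughout: C1 is the benzylic carbinol carbon, C2 the methine, C3 the CH2O carbon, C4 the allylic CH2, C5=C6 the alkene (C6 on the dimethoxyphenyl ring). C1'–C4' are the carbons of the side-chain acid.

## Analysis of the target

Target 19 is open-chain. A three-carbon backbone C1–C2–C3 carries the 4-methoxyphenyl carbinol at C1, a methine at C2 and an acyloxymethyl group at C3. C2 also bears the arm C4H2–C5H=C6H, which ends on the 3,4-dimethoxyphenyl ring. The C3 oxygen is acylated by a (Z)-2-(hydroxymethyl)but-2-enoyl group in which the C4' methyl is cis to the carbonyl, the less stable, angelate-like geometry.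

The only stereocentres are C1 (S) and C2 (S). They are adjacent, and with the chain C3–C2–C1–aryl drawn as a zigzag the C1 hydroxyl and the C4 arm lie on opposite sides (anti).

Three groups are sensitive. The 4-methoxybenzylic alcohol ionises in acid. The Z-enoate can isomerise when its acyl group is activated in the presence of nucleophilic catalysts. The primary ester sits 1,3 to a free secondary hydroxyl and could migrate under base.

The difficulty is threefold: an anti diad must be set in an open chain, two alkenes of defined geometry must be made by different logic, and three hydroxyls must be told apart.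

The strategy rests on the C2–C4 bond. C2 is alpha to C3, which can be raised to the carboxyl level, and the bond lies next to the E C5=C6 alkene conjugated with the dimethoxyphenyl ring. This γ,δ-unsaturated acid pattern is the product signature of a [3,3] shift of the enolate of a 1-arylallyl ester. The C1 hydroxyl is placed where it can chelate that enolate.

## Retrosynthetic reasoning

**Unmasking the side-chain hydroxyl (19 from 18).** The C2' hydroxymethyl group is carried as a silyl ether until the end. It is the only hydroxyl that would let acid 16 esterify itself, and buffered fluoride removes the silyl group without acid at C1 or base near the ester.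

**Ester C3–O bond (18 from 11 and 16).** This cut separates the core from the Z-acid, so that each stereochemical problem is solved on a small molecule. It is placed at the primary oxygen because the hindered secondary benzylic hydroxyl of 11 can be left unprotected. The forward reaction must acylate only the primary hydroxyl and must not isomerise the Z double bond of 16.

**Side-chain acid (16 from 15, 14 and 12).** The C2'–CH2OH bond and the C3'–H bond are cut together, which leads back to the triple bond of 12. Syn addition of a metal hydride across the alkyne, followed by capture of the alkenyl metal species 13 by a one-carbon aldehyde, fixes the Z geometry by mechanism. Doing this on the simple ester 12 means the geometry of 14 can be checked before anything valuable is attached.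

**Oxidation level at C3 (11 from 10).** C3 is traced back to a carboxylic acid so that C2 becomes the alpha carbon of an acid derivative. That is what the rearrangement needs.

**Key disconnection, C2–C4 (10 from 8 via 9).** Cutting C2–C4 and reconnecting C6 to the carboxyl oxygen gives the 1-arylallyl β-hydroxy ester 8. This is the best place to cut for three reasons:
- it joins the two aryl-bearing halves;
- it forms C2 under the influence of the C1 oxygen that is already present;
- it delivers the E styrene in the same event.

A cut at C1–C2 would demand an anti-selective aldol of a γ,δ-unsaturated ester. A cut at C1–aryl would put an enolisable aldehyde next to C2. The precursor 8 has two stereocentres that are made independently, so its synthesis is simple. The forward step must form dianion 9 cleanly and rearrange it through one chair.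

**Hydroxy ester 8 (from 7, then 5 and 6).** The C1 carbinol is traced to the aryl ketone of 7, which a chiral transfer-hydrogenation catalyst can reduce without touching the vinyl group. The ester bond of 7 is made by exchange at the acyl carbon of β-keto ester 6 with alcohol 5. This order avoids coupling a free β-hydroxy acid, which would acylate its own hydroxyl, and needs no protecting group on C1.

**Allylic alcohol 5 (from 4, 3, then 1 and 2).** The C6–vinyl bond is cut to aldehyde 1 and vinyl nucleophile 2. The racemic carbinol 3 is resolved by enzymatic acylation to 4, which is then deacylated to 5. A single enantiomer is needed because the C6 configuration decides which enolate face the allyl terminus reaches in the chair.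

## Alternatives that were turned down

**Alternative 1: asymmetric Prins reaction.**
- Disconnection: C2–C3 and C1–O are cut together. C1 and C2 come from the E alkene of (E)-1-methoxy-4-(penta-1,4-dienyl)benzene A1, and C3 with both oxygens from formaldehyde A3.
- Forward key step: a confined chiral Brønsted acid activates A3, which adds to the alkene carbon that becomes C2. A hemiformal oxygen then closes onto the 4-methoxybenzylic cation at C1 to give the trans-dioxane (4S,5S)-4-(4-methoxyphenyl)-5-(prop-2-enyl)-1,3-dioxane A2.
- For: both stereocentres and the C3 oxygen arise in one catalytic step from an achiral hydrocarbon, and the E geometry of A1 maps onto the anti diad.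
- Against:
  - The cation at C1 is strongly stabilised by the 4-methoxy group, so ring closure is likely stepwise and bond rotation can erode the trans relationship and the enantioselectivity.
  - The terminal alkene of A1 is a second site for A3.
  - A2 still lacks the dimethoxyphenyl ring, so a later cross-metathesis on the allyl group is needed.
  - The methylene acetal must be removed from a 4-methoxybenzylic oxygen with acid strong enough to ionise C1–O.
- Comparison: it is stronger on step economy up to the diad. The chosen route sets C2, the arm and the E alkene in one basic step with two control elements pointing the same way, and C1 never sees strong acid once it is made.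

**Alternative 2: late hydroalumination of a but-2-ynoate.**
- Disconnection: inside the side chain, the C2'–CH2OH and C3'–H bonds are cut. This leads to the but-2-ynoate A4 of the core with its C1 hydroxyl silylated.
- Forward key step: a Lewis-base-modified dialkylaluminium hydride adds syn across the triple bond (hydride to C3', aluminium to C2'). The alkenylaluminium then adds to A3 to give the silyl ether A5 of the target.
- For: the Z geometry comes from the addition mechanism on the substrate itself. The core is acylated with an alkynoic acid that has no geometry to lose and no hydroxyl to protect. On that point it is stronger than the chosen route, where the Z-acid 16 must be transferred intact in step 11.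
- Against:
  - It says nothing about C1, C2 or the cinnamyl arm, so it is a finishing tactic and not a plan for the skeleton.
  - It exposes a fully elaborated ester to a hydride reagent, where reduction at the carbonyl would cut off the side chain.
  - It requires the C1 hydroxyl to be silylated and later freed.
  - The geometry of the new alkene is tested only on the most valuable intermediate.
- Comparison: the chosen route uses the same bond construction early, on ester 12, where failure costs little and 14 can be purified and checked.

**Alternative 3: chelation-controlled aryl Grignard addition.**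
- Disconnection: the C1–aryl bond is cut, giving the aldehyde (S,E)-5-(3,4-dimethoxyphenyl)-2-({[2-(trimethylsilyl)ethoxy]methoxy}methyl)pent-4-enal A6 and 4-methoxyphenylmagnesium bromide A7.
- Forward key step: magnesium bridges the aldehyde oxygen and the acetal-type ether oxygen on C3 in a six-membered chelate. A7 attacks C1 anti to the C2 substituent to give the (1S,2S) carbinol A8.
- For: it is convergent and the aryl group enters late. The two oxygens are differentiated from the start, so no primary-versus-secondary selection is needed when the ester is made. No strong-base enolate chemistry is run on a labile allylic ester.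
- Against:
  - A6 has an enolisable stereocentre next to the aldehyde and meets both a Lewis acid and a basic organometallic, so C2 can racemise.
  - That C2 centre must first be built in several steps, for example by desymmetrising a 2-substituted propane-1,3-diol.
  - Aryl Grignard reagents in ethereal solvent are only moderately chelation-selective because the solvent competes for magnesium.
  - The alkoxymethyl ether must later be removed beside an ionisable benzylic alcohol.
- Comparison: both plans set one centre by a reagent and the second by the substrate. The chosen route makes C1 by a reliable catalyst-controlled reduction and C2 by an intramolecular, doubly controlled shift that also builds the arm and the alkene. It accepts in exchange the selective acylation of a 1,3-diol.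

Key step: step 6

## Route

Assumption (chemistry): the lipase is taken to acylate the (R)-enantiomer of 3, the usual preference for a secondary carbinol flanked by a large aryl and a medium-sized vinyl group. If the preference were reversed, the unreacted alcohol would be carried on in place of 4 and step 3 would fall away.

Step 1
Reactants: 1 3,4-dimethoxybenzaldehyde; 2 vinylmagnesium bromide
Product: 3 rac-1-(3,4-dimethoxyphenyl)prop-2-en-1-ol
Conditions: THF, 0 °C; then sat. aq. NH4Cl
Reagents that add atoms: none
Why: Grignard 1,2-addition of a vinyl nucleophile to an aromatic aldehyde; the C6 carbinol forms as the racemate, which is resolved in step 2, and the mild ammonium chloride quench avoids ionising the allylic benzylic alcohol.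

Step 2
Reactants: 3 rac-1-(3,4-dimethoxyphenyl)prop-2-en-1-ol
Product: 4 (R)-1-(3,4-dimethoxyphenyl)prop-2-enyl acetate
Conditions: Candida antarctica lipase B (immobilised), vinyl acetate, t-BuOMe, 30 °C, stopped below half conversion
Reagents that add atoms: vinyl acetate, C=COC(C)=O
Why: Lipase-catalysed kinetic resolution by irreversible transesterification; the active site accepts the enantiomer with aryl as the large and vinyl as the medium group, which is the (R)-carbinol, so only that half should be acetylated, and stopping early keeps the enantiomeric purity of 4 high.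

Step 3
Reactants: 4 (R)-1-(3,4-dimethoxyphenyl)prop-2-enyl acetate
Product: 5 (R)-1-(3,4-dimethoxyphenyl)prop-2-en-1-ol
Conditions: K2CO3 (cat.), MeOH, 0 °C
Reagents that add atoms: none
Why: Base-catalysed methanolysis cleaves the acyl–oxygen bond and leaves the C6–O bond untouched, so the (R) configuration is retained; cold basic conditions avoid ionisation of the doubly activated position.

Step 4
Reactants: 5 (R)-1-(3,4-dimethoxyphenyl)prop-2-en-1-ol; 6 ethyl 3-(4-methoxyphenyl)-3-oxopropanoate
Product: 7 (R)-1-(3,4-dimethoxyphenyl)prop-2-enyl 3-(4-methoxyphenyl)-3-oxopropanoate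
Conditions: DMAP (0.2 equiv), 4 Å MS, toluene, 110 °C
Reagents that add atoms: none
Why: DMAP-catalysed transesterification of a β-keto ester, which proceeds through the aroylketene after loss of ethanol and needs no acid or coupling agent; the basic medium keeps the ionisable arylallyl C–O bond intact and the sieves take up the ethanol.

Step 5
Reactants: 7 (R)-1-(3,4-dimethoxyphenyl)prop-2-enyl 3-(4-methoxyphenyl)-3-oxopropanoate
Product: 8 (R)-1-(3,4-dimethoxyphenyl)prop-2-enyl (S)-3-hydroxy-3-(4-methoxyphenyl)propanoate
Conditions: RuCl(p-cymene)[(S,S)-TsDPEN] (1 mol %), HCO2H/Et3N (1:1), EtOAc, 25 °C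
Reagents that add atoms: none
Why: Noyori-type asymmetric transfer hydrogenation; the (S,S)-catalyst should deliver hydride to the aryl ketone in the sense known for aryl alkyl ketones, setting C1 as (S) under catalyst control, while outer-sphere hydride transfer leaves the vinyl group and the allylic ester alone and the amine-rich formate keeps the medium from being acidic.

Step 6
Reactants: 8 (R)-1-(3,4-dimethoxyphenyl)prop-2-enyl (S)-3-hydroxy-3-(4-methoxyphenyl)propanoate
Product: 10 (2R,3S)-2-[(E)-3-(3,4-dimethoxyphenyl)prop-2-enyl]-3-hydroxy-3-(4-methoxyphenyl)propanoic acid, via chelated dilithium alkoxide–enolate 9 (not isolated)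
Conditions: LiN(i-Pr)2 (2.3 equiv), THF, −78 °C (8 added to the base), then −78 → 23 °C; cold 0.5 M HCl to pH 3
Reagents that add atoms: lithium diisopropylamide, [Li+].CC(C)[N-]C(C)C (its lithium is present in 9 only; 10 takes up nothing but hydrogen)
Why: Adding 8 to excess amide base removes the hydroxyl proton and then an alpha proton to give dianion 9, in which lithium bridges the C1 alkoxide and the enolate oxygen; this fixes the enolate geometry (enolate oxygen cis to C1), and once both charges are in place retro-aldol cleavage is no longer a low-energy path. On warming, the allyl vinyl ether array of 9 undergoes a concerted suprafacial [3,3] shift, an ester enolate (Ireland–Claisen) rearrangement whose closest precedent is the rearrangement of allyl β-hydroxy ester dianions; it forms C2–C4, breaks C6–O and moves the double bond to C5=C6, and no ring is closed. The one new stereocentre, C2, is controlled by two elements that agree: the chelate ring exposes the enolate face anti to the 4-methoxyphenyl group on C1, the sense seen in alkylations of such dianions, which leads to the anti acid. In the chair transition state with the dimethoxyphenyl group equatorial, the (R) configuration at C6 combined with this enolate geometry places the allyl terminus on that same face, so both elements lead to (2R). The equatorial aryl group makes the new alkene E, and the conjugation that develops with the ring lowers the barrier, so the shift should run near room temperature before the enolate can fragment. The step therefore needs face selectivity at C2, E selectivity and a chair rather than a boat; these are secured by the chelate and by using a single enantiomer of 5, since the epimer at C6 would be mismatched. C1 is carried through as its alkoxide and is not affected, and mild acidification liberates 10.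

Step 7
Reactants: 10 (2R,3S)-2-[(E)-3-(3,4-dimethoxyphenyl)prop-2-enyl]-3-hydroxy-3-(4-methoxyphenyl)propanoic acid
Product: 11 (1S,2S)-2-[(E)-3-(3,4-dimethoxyphenyl)prop-2-enyl]-1-(4-methoxyphenyl)propane-1,3-diol
Conditions: LiAlH4, THF, 0 → 40 °C; then H2O, aq. NaOH
Reagents that add atoms: none
Why: LiAlH4 reduction of the lithium carboxylate to the primary alcohol; the isolated styrene is inert, C2 cannot epimerise next to a carboxylate, and the descriptor at C2 changes from R to S only because the substituent priorities change.

Step 8
Reactants: 12 methyl but-2-ynoate
Product: 14 methyl (Z)-2-(hydroxymethyl)but-2-enoate, via methyl (E)-2-(diisobutylalumanyl)but-2-enoate 13 (not isolated)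
Conditions: i-Bu2AlH, HMPA, THF, 0 °C; then CH2O (gas, from cracked paraformaldehyde), 0 → 23 °C; aq. potassium sodium tartrate
Reagents that add atoms: formaldehyde, C=O; diisobutylaluminium hydride, CC(C)C[AlH]CC(C)C (its aluminium is present in 13 only)
Why: Syn hydroalumination of an alkynoate by the i-Bu2AlH–HMPA complex puts hydride on C3' and aluminium on C2', and aldol-type capture of the alkenylaluminium by formaldehyde with retention leaves the C4' methyl cis to the ester (Z); the temperature is kept low so that 13 does not equilibrate through its allenolate form.

Step 9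
Reactants: 14 methyl (Z)-2-(hydroxymethyl)but-2-enoate
Product: 15 methyl (Z)-2-{[tert-butyl(dimethyl)silyl]oxymethyl}but-2-enoate
Conditions: TBSCl, imidazole, CH2Cl2, 0 → 23 °C
Reagents that add atoms: tert-butyldimethylsilyl chloride, CC(C)(C)[Si](C)(C)Cl
Why: Standard silylation of a primary allylic alcohol; it masks the hydroxyl so that the acid cannot acylate itself in step 11.

Step 10
Reactants: 15 methyl (Z)-2-{[tert-butyl(dimethyl)silyl]oxymethyl}but-2-enoate
Product: 16 (Z)-2-{[tert-butyl(dimethyl)silyl]oxymethyl}but-2-enoic acid
Conditions: LiOH·H2O, THF/H2O (3:1), 0 → 23 °C; cold 0.5 M HCl to pH 4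
Reagents that add atoms: lithium hydroxide, [Li+].[OH-] (its oxygen becomes the carboxyl OH)
Why: Saponification of a methyl ester; mild temperature and a short reaction time are chosen because isomerisation of such Z-enoates by hydroxide needs far more forcing conditions, and the silyl ether is stable to aqueous LiOH.

Step 11
Reactants: 16 (Z)-2-{[tert-butyl(dimethyl)silyl]oxymethyl}but-2-enoic acid; 11 (1S,2S)-2-[(E)-3-(3,4-dimethoxyphenyl)prop-2-enyl]-1-(4-methoxyphenyl)propane-1,3-diol
Product: 18 (2S,3S)-2-[(E)-3-(3,4-dimethoxyphenyl)prop-2-enyl]-3-hydroxy-3-(4-methoxyphenyl)propyl (Z)-2-{[tert-butyl(dimethyl)silyl]oxymethyl}but-2-enoate, via mixed 2,4,6-trichlorobenzoic anhydride 17 (not isolated)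
Conditions: 16, 2,4,6-Cl3C6H2COCl, Et3N, toluene, 23 °C; then 11, 60 °C
Reagents that add atoms: 2,4,6-trichlorobenzoyl chloride, O=C(Cl)c1c(Cl)cc(Cl)cc1Cl (its atoms are present in 17 only)
Why: Yamaguchi-type mixed-anhydride esterification run without a nucleophilic pyridine catalyst, because conjugate addition of such catalysts to the activated acyl group is what isomerises Z-2-substituted but-2-enoates; the hindered anhydride should acylate the primary hydroxyl of 11 in preference to the secondary benzylic one.

Step 12
Reactants: 18 (2S,3S)-2-[(E)-3-(3,4-dimethoxyphenyl)prop-2-enyl]-3-hydroxy-3-(4-methoxyphenyl)propyl (Z)-2-{[tert-butyl(dimethyl)silyl]oxymethyl}but-2-enoate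
Product: 19 (2S,3S)-2-[(E)-3-(3,4-dimethoxyphenyl)prop-2-enyl]-3-hydroxy-3-(4-methoxyphenyl)propyl (Z)-2-(hydroxymethyl)but-2-enoate
Conditions: HF·pyridine, pyridine, THF, 0 → 23 °C
Reagents that add atoms: none
Why: Fluoride cleavage of a primary silyl ether; buffering with pyridine avoids acid ionisation of the 4-methoxybenzylic alcohol, and the absence of a basic fluoride source avoids acyl migration to the C1 hydroxyl.

## Compound list

1 | 3,4-dimethoxybenzaldehyde | COc1ccc(C=O)cc1OC | starting material
2 | vinylmagnesium bromide | C=C[Mg]Br | starting material
3 | rac-1-(3,4-dimethoxyphenyl)prop-2-en-1-ol | C=CC(O)c1ccc(OC)c(OC)c1 | intermediate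
4 | (R)-1-(3,4-dimethoxyphenyl)prop-2-enyl acetate | C=C[C@@H](OC(C)=O)c1ccc(OC)c(OC)c1 | intermediate
5 | (R)-1-(3,4-dimethoxyphenyl)prop-2-en-1-ol | C=C[C@@H](O)c1ccc(OC)c(OC)c1 | intermediate
6 | ethyl 3-(4-methoxyphenyl)-3-oxopropanoate | CCOC(=O)CC(=O)c1ccc(OC)cc1 | starting material
7 | (R)-1-(3,4-dimethoxyphenyl)prop-2-enyl 3-(4-methoxyphenyl)-3-oxopropanoate | C=C[C@@H](OC(=O)CC(=O)c1ccc(OC)cc1)c1ccc(OC)c(OC)c1 | intermediate
8 | (R)-1-(3,4-dimethoxyphenyl)prop-2-enyl (S)-3-hydroxy-3-(4-methoxyphenyl)propanoate | C=C[C@@H](OC(=O)C[C@H](O)c1ccc(OC)cc1)c1ccc(OC)c(OC)c1 | intermediate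
9 | dilithium alkoxide–enolate of 8 (enolate oxygen cis to C1, lithium bridging both oxygens) | C=C[C@@H](O/C([O-])=C/[C@H]([O-])c1ccc(OC)cc1)c1ccc(OC)c(OC)c1.[Li+].[Li+] | intermediate (not isolated)
10 | (2R,3S)-2-[(E)-3-(3,4-dimethoxyphenyl)prop-2-enyl]-3-hydroxy-3-(4-methoxyphenyl)propanoic acid | OC(=O)[C@H](C/C=C/c1ccc(OC)c(OC)c1)[C@H](O)c1ccc(OC)cc1 | intermediate
11 | (1S,2S)-2-[(E)-3-(3,4-dimethoxyphenyl)prop-2-enyl]-1-(4-methoxyphenyl)propane-1,3-diol | OC[C@H](C/C=C/c1ccc(OC)c(OC)c1)[C@H](O)c1ccc(OC)cc1 | intermediate
12 | methyl but-2-ynoate | CC#CC(=O)OC | starting material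
13 | methyl (E)-2-(diisobutylalumanyl)but-2-enoate | C/C=C(/[Al](CC(C)C)CC(C)C)C(=O)OC | intermediate (not isolated)
14 | methyl (Z)-2-(hydroxymethyl)but-2-enoate | C/C=C(/CO)C(=O)OC | intermediate
15 | methyl (Z)-2-{[tert-butyl(dimethyl)silyl]oxymethyl}but-2-enoate | C/C=C(/CO[Si](C)(C)C(C)(C)C)C(=O)OC | intermediate
16 | (Z)-2-{[tert-butyl(dimethyl)silyl]oxymethyl}but-2-enoic acid | C/C=C(/CO[Si](C)(C)C(C)(C)C)C(=O)O | intermediate
17 | (Z)-2-{[tert-butyl(dimethyl)silyl]oxymethyl}but-2-enoic 2,4,6-trichlorobenzoic anhydride | C/C=C(/CO[Si](C)(C)C(C)(C)C)C(=O)OC(=O)c1c(Cl)cc(Cl)cc1Cl | intermediate (not isolated)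
18 | (2S,3S)-2-[(E)-3-(3,4-dimethoxyphenyl)prop-2-enyl]-3-hydroxy-3-(4-methoxyphenyl)propyl (Z)-2-{[tert-butyl(dimethyl)silyl]oxymethyl}but-2-enoate | C/C=C(/CO[Si](C)(C)C(C)(C)C)C(=O)OC[C@H](C/C=C/c1ccc(OC)c(OC)c1)[C@H](O)c1ccc(OC)cc1 | intermediate
19 | (2S,3S)-2-[(E)-3-(3,4-dimethoxyphenyl)prop-2-enyl]-3-hydroxy-3-(4-methoxyphenyl)propyl (Z)-2-(hydroxymethyl)but-2-enoate | C/C=C(/CO)C(=O)OC[C@H](C/C=C/c1ccc(OC)c(OC)c1)[C@H](O)c1ccc(OC)cc1 | target

## Step count and least certain steps

Total step count: 12. Longest linear sequence: 9 steps (steps 1–7, 11 and 12); the side-chain acid is made in 3 steps (8–10).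

**Step 6 (key step).**
- What may go wrong:
  - retro-aldol fragmentation at the mono-alkoxide stage if the second deprotonation lags;
  - loss of the allyloxide from the enolate on warming before the shift takes place;
  - competing deprotonation at the doubly activated C6–H;
  - leakage through a boat or the axial-aryl chair, which would lower the selectivity at C2 or the E selectivity.
- Fallback: a Fráter–Seebach alkylation replaces the rearrangement. It sets out from 6, with racemic 3 as the source of the electrophile, and returns to the route at 11. Keto ester 6 is hydrogenated (RuCl2[(R)-BINAP], H2, EtOH, the ligand enantiomer expected to give the (S)-carbinol from an aryl keto ester) to ethyl (S)-3-hydroxy-3-(4-methoxyphenyl)propanoate F1. Racemic 3 is treated with PBr3 in Et2O at 0 °C, which should give with allylic transposition the conjugated bromide (E)-4-(3-bromoprop-1-enyl)-1,2-dimethoxybenzene F2. F1 is doubly deprotonated with LiN(i-Pr)2 (2.2 equiv, THF, −78 → −20 °C) and alkylated in the same flask with F2, anti to the aryl group of the chelate. This should give ethyl (2R,3S)-2-[(E)-3-(3,4-dimethoxyphenyl)prop-2-enyl]-3-hydroxy-3-(4-methoxyphenyl)propanoate F3, which LiAlH4 in THF reduces to 11.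

**Step 4.**
- What may go wrong: at 110 °C the arylallyl ester may undergo a 1,3-acyloxy shift to the conjugated primary ester, or a Carroll-type [3,3] shift of the enol with loss of carbon dioxide, or ionise with loss of configuration at C6.
- Fallback: the keto ester is built by low-temperature C–C bond formation instead of acyl exchange. It sets out from 4 and returns at 7. Acetate 4 (2 equiv) is deprotonated with LiN(SiMe3)2 in THF at −78 °C and C-acylated with 4-methoxybenzoyl chloride (crossed Claisen condensation). The second equivalent of enolate takes up the acidic proton of the product and is recovered as 4. No new isolable compound is made, and step 3 is bypassed.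

**Step 5.**
- What may go wrong: incomplete facial control in the hydride transfer to the electron-rich aryl ketone, which would carry through as a diastereomer, or solvolysis of the arylallyl ester in the formate medium.
- Fallback: C1 is set before the ester bond is made. It sets out from 6 and returns at 8. Keto ester 6 is hydrogenated as above to ethyl (S)-3-hydroxy-3-(4-methoxyphenyl)propanoate F1. This is silylated (Et3SiCl, imidazole, CH2Cl2) to ethyl (S)-3-(4-methoxyphenyl)-3-(triethylsilyloxy)propanoate F4 and saponified (LiOH, THF/H2O, 0 °C) to (S)-3-(4-methoxyphenyl)-3-(triethylsilyloxy)propanoic acid F5. F5 is coupled with 5 (EDC·HCl, DMAP, CH2Cl2, 0 °C) to give (R)-1-(3,4-dimethoxyphenyl)prop-2-enyl (S)-3-(4-methoxyphenyl)-3-(triethylsilyloxy)propanoate F6. Buffered fluoride (Bu4NF, AcOH, THF, 0 °C) then frees 8.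

**Step 8.**
- What may go wrong: equilibration of the alkenylaluminium through its allenolate form with loss of the Z geometry, hydride attack at the ester carbonyl, or inefficient capture of gaseous formaldehyde.
- Fallback: the same geometry is fixed by a syn hydrostannation and the carbon is added by cross-coupling. It sets out from 12 and returns at 14. Ester 12 is hydrostannylated (Bu3SnH, the zerovalent palladium complex Pd(PPh3)4, THF) to methyl (E)-2-(tributylstannyl)but-2-enoate F7. Iodine in CH2Cl2 at 0 °C converts F7 with retention to methyl (E)-2-iodobut-2-enoate F8. A Stille coupling of F8 with Bu3SnCH2OH (Pd(PPh3)4, dioxane, 80 °C) gives 14.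

**Step 11.**
- What may go wrong: Z to E isomerisation of the activated acyl group, acylation at the benzylic hydroxyl or at both hydroxyls, or sluggish reaction in the absence of a nucleophilic catalyst.
- Fallback: the ester is made by bond formation at the alkyl carbon, so that the acyl group is never activated. It sets out from 11 and returns at 18. Diol 11 is sulfonylated at the primary hydroxyl (TsCl, Et3N, cat. Me3N·HCl, CH2Cl2, −10 °C) to (2S,3S)-2-[(E)-3-(3,4-dimethoxyphenyl)prop-2-enyl]-3-hydroxy-3-(4-methoxyphenyl)propyl 4-methylbenzenesulfonate F9. F9 is displaced by the carboxylate of 16 (Cs2CO3, DMF, 50 °C) to give 18.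

## Further compounds

F1 | step 6 | ethyl (S)-3-hydroxy-3-(4-methoxyphenyl)propanoate | CCOC(=O)C[C@H](O)c1ccc(OC)cc1
F2 | step 6 | (E)-4-(3-bromoprop-1-enyl)-1,2-dimethoxybenzene | BrC/C=C/c1ccc(OC)c(OC)c1
F3 | step 6 | ethyl (2R,3S)-2-[(E)-3-(3,4-dimethoxyphenyl)prop-2-enyl]-3-hydroxy-3-(4-methoxyphenyl)propanoate | CCOC(=O)[C@H](C/C=C/c1ccc(OC)c(OC)c1)[C@H](O)c1ccc(OC)cc1
F0 | step 4 | none | none
F4 | step 5 | ethyl (S)-3-(4-methoxyphenyl)-3-(triethylsilyloxy)propanoate | CCOC(=O)C[C@H](O[Si](CC)(CC)CC)c1ccc(OC)cc1
F5 | step 5 | (S)-3-(4-methoxyphenyl)-3-(triethylsilyloxy)propanoic acid | OC(=O)C[C@H](O[Si](CC)(CC)CC)c1ccc(OC)cc1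
F6 | step 5 | (R)-1-(3,4-dimethoxyphenyl)prop-2-enyl (S)-3-(4-methoxyphenyl)-3-(triethylsilyloxy)propanoate | C=C[C@@H](OC(=O)C[C@H](O[Si](CC)(CC)CC)c1ccc(OC)cc1)c1ccc(OC)c(OC)c1
F7 | step 8 | methyl (E)-2-(tributylstannyl)but-2-enoate | C/C=C(/[Sn](CCCC)(CCCC)CCCC)C(=O)OC
F8 | step 8 | methyl (E)-2-iodobut-2-enoate | C/C=C(/I)C(=O)OC
F9 | step 11 | (2S,3S)-2-[(E)-3-(3,4-dimethoxyphenyl)prop-2-enyl]-3-hydroxy-3-(4-methoxyphenyl)propyl 4-methylbenzenesulfonate | Cc1ccc(cc1)S(=O)(=O)OC[C@H](C/C=C/c1ccc(OC)c(OC)c1)[C@H](O)c1ccc(OC)cc1
A1 | alternative 1 | (E)-1-methoxy-4-(penta-1,4-dienyl)benzene | C=CC/C=C/c1ccc(OC)cc1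
A2 | alternative 1 | (4S,5S)-4-(4-methoxyphenyl)-5-(prop-2-enyl)-1,3-dioxane | O1C[C@H](CC=C)[C@H](OC1)c1ccc(OC)cc1
A3 | alternative 1 | formaldehyde | C=O
A4 | alternative 2 | (2S,3S)-2-[(E)-3-(3,4-dimethoxyphenyl)prop-2-enyl]-3-(4-methoxyphenyl)-3-(triethylsilyloxy)propyl but-2-ynoate | CC#CC(=O)OC[C@H](C/C=C/c1ccc(OC)c(OC)c1)[C@H](O[Si](CC)(CC)CC)c1ccc(OC)cc1
A5 | alternative 2 | (2S,3S)-2-[(E)-3-(3,4-dimethoxyphenyl)prop-2-enyl]-3-(4-methoxyphenyl)-3-(triethylsilyloxy)propyl (Z)-2-(hydroxymethyl)but-2-enoate | C/C=C(/CO)C(=O)OC[C@H](C/C=C/c1ccc(OC)c(OC)c1)[C@H](O[Si](CC)(CC)CC)c1ccc(OC)cc1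
A6 | alternative 3 | (S,E)-5-(3,4-dimethoxyphenyl)-2-({[2-(trimethylsilyl)ethoxy]methoxy}methyl)pent-4-enal | C[Si](C)(C)CCOCOC[C@H](C/C=C/c1ccc(OC)c(OC)c1)C=O
A7 | alternative 3 | 4-methoxyphenylmagnesium bromide | COc1ccc([Mg]Br)cc1
A8 | alternative 3 | (1S,2S,E)-5-(3,4-dimethoxyphenyl)-1-(4-methoxyphenyl)-2-({[2-(trimethylsilyl)ethoxy]methoxy}methyl)pent-4-en-1-ol | C[Si](C)(C)CCOCOC[C@H](C/C=C/c1ccc(OC)c(OC)c1)[C@H](O)c1ccc(OC)cc1
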